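The readings were generated by integration for an exercise, noise included.

0.050 M of substrate in the flask against 0.025 M in the elm run was the number I started from, and both carried 0.600 equiv of reagent.

| flask | substrate | reagent | remark | time |
|---|---|---|---|---|
| elm | 0.025 M | 0.60 equiv | run made earlier |  |
| alder | 0.038 M | 0.60 equiv | run made earlier |  |
| oak | 0.050 M | 0.30 equiv | run made earlier |  |
| flask | 0.050 M | 0.600 equiv |  | 25 h |

| run | time / h | target / % | substrate / % |
|---|---|---|---|
| elm | 2.00 | 13 | 80 |
| elm | 5.00 | 22 | 67 |
| elm | 10.0 | 20 | 58 |
| elm | 15.0 | 23 | 58 |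
| alder | 2.00 | 19 | 76 |
| alder | 5.00 | 23 | 62 |
| alder | 10.0 | 25 | 50 |
| alder | 15.0 | 34 | 54 |
| oak | 1.33 | 8 | 87 |
| oak | 3.00 | 13 | 77 |
| oak | 6.00 | 20 | 77 |
| oak | 15.0 | 15 | 71 |

(readings scatter by 2 percentage points)

- a reading of substrate is of its free form alone

- amount of target in percent of the substrate charged, at 2.5 h, 8.0 h, 15 h and 25 h

I read the runs as a bimolecular reaction. The used fraction x of substrate then grows at the rate k c (1 − x)(e − x), where c is the substrate charge and e the equivalents. Integrated in closed form, x depends on the product c t, so long as e stays fixed and bimolecular steps are what runs. I therefore carried a matched time: the time at which a more dilute run reaches the state of the flask, which is the flask's time multiplied by the ratio of the charges.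

For 2.5 h the matched time in the elm run was 5.00 h, and elm read 22% of target at 5.00 h. I took that value. For 8.0 h the alder run matched at 10.5 h, and alder read 25% at 10.0 h, which I took as well.

Later times matched beyond the readings of elm and alder, so for 15 h I took the last two alder readings as a level, 29.5%. Oak's target went from 20% to 15%, which suggested a sag. That was the weak link, since it rested on two readings with a scatter of 2 percentage points.

I reforged it with the selectivity, meaning target per substrate used, pooled over the runs. It read 0.702 at the first readings and 0.615 at the last. Scaling the level by that ratio, I committed to 25.8% at 25 h.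

The forecast gave 18%, 28%, 31% and 31%, on the ground that “Target looks stable once formed, so it should stay flat.” My reckoning fell at the end, and the forecast's did not.

The flask gave 22.1%, 29.5%, 28.4% and 25.3%. Between 12.5 h and 25.0 h the flask's substrate went from 50.1% to 49.4%, while its isomer of the product went from 20.8% to 25.3%.

    substrate + reagent ⇌ target (K = 160 L mol⁻¹, k = 0.00170 L mol⁻¹ s⁻¹)
    substrate + reagent ⇌ isomer of the product (K = 6300 L mol⁻¹, k = 8.60 × 10⁻⁴ L mol⁻¹ s⁻¹)
    reagent ⇌ dormant form (K = 1.80, k = 6.90 × 10⁻⁶ s⁻¹)

At the matched 5.00 h elm had read 22% of target and 67% of substrate. The flask at 2.50 h held 22.1% of target and 66.0% of substrate.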